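The carbocycle (C4a, C5–C8, C8a in chromene numbering) contains dimethylketene dimer: C5(=O)–C6Me2–C7(=O)–C8Me2 is the carbon ring of 2,2,4,4-tetramethylcyclobutane-1,3-dione, and C4a/C8a are an acetate unit. The key step inserts lithio ethyl acetate into one C(O)–CMe2 bond of this commercial cyclobutanedione (aldol addition, retro-aldol ring opening, Dieckmann closure), so that the four-membered ring grows in one flask into the six-membered ring of syncarpic acid. The dihydropyran ring, the spiro centre and C4 then come from a three-component Knoevenagel/oxa-Diels–Alder reaction of syncarpic acid, 3-methylbutanal and (−)-β-pinene, which brings both pinane stereocentres.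

Key step: step 1

Remark: the pinane descriptors of the target (1'R,5'S) correspond to (1S,5S)-(−)-β-pinene (the change at C-1 is a CIP priority effect only); 5 is drawn as the triketo tautomer although it is largely enolised; LDA is taken as the commercial solution.

Step 1
Reactants: 1 2,2,4,4-tetramethylcyclobutane-1,3-dione; 2 ethyl acetate
Product: 5 syncarpic acid, via lithium aldolate 3 (not isolated), via open-chain keto ester enolate 4 (not isolated)
Conditions: LDA (1.05 equiv), THF, −78 °C; then 1, −78 → 0 °C; LDA (1.2 equiv), 0 °C → reflux; 2 M HCl
Reagents that add atoms: none
Why: Proposed new method: lithio ethyl acetate should add to one strained, non-enolisable C=O of 1 (aldol addition) and alkoxide 3 should cleave the adjacent C(O)–CMe2 ring bond by retro-aldol fragmentation, driven by release of cyclobutane strain, to give after proton transfer the β-keto ester enolate 4. The second charge of LDA then forms the isopropyl ketone enolate, whose CMe2 carbon attacks the ester carbonyl in a 6-(enolendo)-exo-trig Dieckmann closure with loss of ethoxide, so the only ring formed is the cyclohexanetrione, which is the four-membered ring enlarged by the two acetate carbons. The closest known reaction types are the base-induced ring opening of 1 and of its 3-hydroxy adducts to 2,2,4-trimethyl-3-oxopentanoyl derivatives, and the Dieckmann closure by which base-catalysed trimerisation of dimethylketene ends in hexamethylcyclohexane-1,3,5-trione and 3,5-dioxoalkanoates give phloroglucinol-type triones; new is an ester enolate as the inserted two-carbon unit and a closure that has to run through a dianion. No stereocentre is formed. The step needs mono-addition to 1 and C- rather than O-acylation in the closure: the first should follow from the 1:1 stoichiometry at −78 °C, because the remaining C=O of the anionic aldolate is more hindered and less electrophilic than that of 1, and the second from reversibility, because ethoxide reopens an enol lactone while the enolate of 5, a vinylogous carboxylate, is the thermodynamic sink.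

Step 2
Reactants: 5 syncarpic acid; 6 3-methylbutanal; 7 (−)-β-pinene
Product: 9 target spirochromenedione, via alkylidene trione 8 (not isolated)
Conditions: EDDA (10 mol %), 6 (1.5 equiv), 7 (3 equiv), PhMe, 80 °C, sealed tube; chromatography
Reagents that add atoms: none
Why: Domino Knoevenagel condensation/inverse-electron-demand oxa-Diels–Alder reaction, in which ammonium acetate catalysis condenses 6 on C-6 of 5 to the s-cis-locked 1-oxadiene 8, whose β-carbon bonds to the CH2 terminus and whose carbonyl oxygen bonds to the more substituted C-2 of 7 on the face anti to the gem-dimethyl bridge (spiro centre R, pinane centres untouched), while the orientation that places the C-3 methylene of 7 rather than its bridgehead under the trione ring should set C-4 as S, the C-4 epimer being the expected by-product to be removed by chromatography.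

Compound list
1 | 2,2,4,4-tetramethylcyclobutane-1,3-dione (dimethylketene dimer) | CC1(C)C(=O)C(C)(C)C1=O | starting material
2 | ethyl acetate | CCOC(C)=O | starting material
3 | lithium 1-(2-ethoxy-2-oxoethyl)-2,2,4,4-tetramethyl-3-oxocyclobutan-1-olate | CCOC(=O)CC1([O-])C(C)(C)C(=O)C1(C)C.[Li+] | intermediate
4 | lithium enolate of ethyl 4,4,6-trimethyl-3,5-dioxoheptanoate | CCOC(=O)C=C([O-])C(C)(C)C(=O)C(C)C.[Li+] | intermediate
5 | syncarpic acid, 2,2,4,4-tetramethylcyclohexane-1,3,5-trione | CC1(C)C(=O)CC(=O)C(C)(C)C1=O | intermediate
6 | 3-methylbutanal (isovaleraldehyde) | CC(C)CC=O | starting material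
7 | (−)-β-pinene, (1S,5S)-6,6-dimethyl-2-methylidenebicyclo[3.1.1]heptane | C=C1CC[C@H]2C[C@@H]1C2(C)C | starting material
8 | 2,2,4,4-tetramethyl-6-(3-methylbutylidene)cyclohexane-1,3,5-trione | CC(C)CC=C1C(=O)C(C)(C)C(=O)C(C)(C)C1=O | intermediate
9 | CNP0231252.1, (1'R,2R,4S,5'S)-6,6,6',6',8,8-hexamethyl-4-(2-methylpropyl)-3,4-dihydrospiro[chromene-2,2'-bicyclo[3.1.1]heptane]-5,7(6H,8H)-dione | CC(C)C[C@H]1C[C@@]2(CC[C@H]3C[C@@H]2C3(C)C)OC2=C1C(=O)C(C)(C)C(=O)C2(C)C | target

Total step count: 2
Longest linear sequence: 2

Steps most likely to fail (the route has only two steps, so both are ranked):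

1. Step 1. The sequence may stall after ring opening, because the ester carbonyl of 4 is deactivated once its acidic methylene is deprotonated, so that the hindered isopropyl ketone enolate closes too slowly. A second addition of the ester enolate to the dione may also consume material. Fallback (known chemistry), setting out from 1 and returning at 5: methoxide-catalysed methanolysis of 1 (NaOMe cat., MeOH) should give methyl 2,2,4-trimethyl-3-oxopentanoate F1. Its enolate (LDA, THF, −78 °C, magnesium counter-ion from MgBr2·OEt2 to favour carbon) is C-acetylated with acetyl chloride to methyl 2,2,4,4-tetramethyl-3,5-dioxohexanoate F2. LDA then forms the methyl ketone enolate, which closes onto the ester by Dieckmann condensation to 5. Here the two carbons enter as an acetyl electrophile after the four-membered ring is opened, so the closing nucleophile is an unhindered methyl ketone enolate and the ester has no acidic α-hydrogen.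

2. Step 2. At the temperature needed for cycloaddition, the heterodiene 8 may tautomerise or add a second molecule of 5. β-Pinene may react by an ene pathway or isomerise under the acidic catalyst. Discrimination between the two orientations that decide C-4 may be low. Fallback, setting out from 5 and returning at 9: 5, 6 and piperidine (CH2Cl2, rt) should give the isolable Mannich base 3-hydroxy-4,4,6,6-tetramethyl-2-[3-methyl-1-(piperidin-1-yl)butyl]cyclohex-2-ene-1,5-dione F3 (racemic at the aminated carbon). TsOH·H2O (1.0 equiv) in CH2Cl2 at 0 °C → rt then releases 8 by loss of piperidine in the presence of 7 (3 equiv), so that cycloaddition runs at low temperature with the acid consumed as its piperidinium salt, and the route is rejoined at 9.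

Further compounds
F1 | step 1 | methyl 2,2,4-trimethyl-3-oxopentanoate | COC(=O)C(C)(C)C(=O)C(C)C
F2 | step 1 | methyl 2,2,4,4-tetramethyl-3,5-dioxohexanoate | COC(=O)C(C)(C)C(=O)C(C)(C)C(C)=O
F3 | step 2 | 3-hydroxy-4,4,6,6-tetramethyl-2-[3-methyl-1-(piperidin-1-yl)butyl]cyclohex-2-ene-1,5-dione (racemic) | CC(C)CC(N1CCCCC1)C1=C(O)C(C)(C)C(=O)C(C)(C)C1=O
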